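## Retrosynthetic overview

1. Feature: ring A (C1–C2–O3–C4–C5) of the 3,7-dioxabicyclo[3.3.0]octane is read as two parts. C2–O3–C4 is the carbonyl ylide of O-benzylvanillin. C1=C5 is an enediol whose two cis oxygens become the bridgehead hydroxyls and whose two ester carbons become C8 (on C1) and C6 (on C5).
2. 21 <= 20 <= 19 by debenzylation and diacetal hydrolysis. Ring B is closed last at C6–O7 by capture of a benzylic cation, after the second aryl group has been added to lactone 14.
3. 14 <= 11 by telling the equatorial C5 ester (C6) from the axial C1 ester (C8): the first is hydrolysed, the second is reduced.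
4. 11 <= ylide 10 (from α-chloro silylmethyl ether 9) + enediol diester 5 (two steps from dimethyl L-tartrate). The enediol is masked as a chiral, C2-symmetric butane-2,3-diacetal, because the fluoride that frees the ylide would bind any chiral Lewis acid.
5. Ring order: ring A (step 5); ring B as lactone (step 7), reopened (step 8), closed for good (step 10).

Key step: step 5

Remark: core atoms keep the target numbering (C1, C2, O3, C4, C5, C6, O7, C8) in all intermediates, Ar = 4-benzyloxy-3-methoxyphenyl, and the sense of induction in step 5 rests on the steric model given there.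

## Route

Step 1
Reactants: 1 dimethyl L-tartrate; 2 butane-2,3-dione
Product: 3 dimethyl (2R,3R,5R,6R)-5,6-dimethoxy-5,6-dimethyl-1,4-dioxane-2,3-dicarboxylate
Conditions: HC(OMe)3 (4 equiv), CSA (0.1 equiv), MeOH, reflux
Reagents that add atoms: trimethyl orthoformate, COC(OC)OC (the two acetal OMe groups)
Why: Acid-catalysed butane-2,3-diacetal formation (double transketalisation under thermodynamic control): the trans-diol of 1 closes a chair 1,4-dioxane with both esters equatorial and both OMe groups axial (anomeric effect), so the tartrate centres set both new acetal centres as R.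

Step 2
Reactants: 3 diacetal of dimethyl L-tartrate
Product: 5 dimethyl (5R,6R)-5,6-dimethoxy-5,6-dimethyl-5,6-dihydro-1,4-dioxine-2,3-dicarboxylate, via α-iodo diester 4 (not isolated)
Conditions: LDA (2.3 equiv), THF, −78 °C; I2 (1.2 equiv), −78 °C → rt
Reagents that add atoms: none
Why: Enolate iodination followed by E1cB loss of HI with the second equivalent of LDA, a dehydrogenation known for this class of tartrate diacetals; both tartrate centres vanish, the acetal centres keep the chirality, and the ring locks the enediol in the Z geometry that a cis-diol needs and that free (E)-dihydroxyfumarate lacks.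

Step 3
Reactants: 6 4-benzyloxy-3-methoxybenzaldehyde; 7 (trimethylsilyl)methanol
Product: 8 4-benzyloxy-3-methoxybenzaldehyde bis[(trimethylsilyl)methyl] acetal
Conditions: 7 (2.5 equiv), TsOH·H2O (2 mol %), cyclohexane, Dean–Stark, reflux
Reagents that add atoms: none
Why: Acid-catalysed acetalisation with azeotropic removal of water; the symmetrical acetal is used so that the next step can expel only a silylmethoxy group.

Step 4
Reactants: 8 bis(silylmethyl) acetal
Product: 9 [chloro(4-benzyloxy-3-methoxyphenyl)methoxy]methyl-trimethylsilane (racemic)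
Conditions: AcCl (1.1 equiv), SOCl2 (2 mol %), CH2Cl2, 0 °C; volatiles off at 0.1 mbar, used at once
Reagents that add atoms: acetyl chloride, CC(=O)Cl (chlorine)
Why: Cleavage of an acetal by an acyl chloride to the α-chloro ether, driven by formation of the acetate and fast for a p-alkoxybenzylic acetal; the new centre is racemic and is lost again in the ylide.

Step 5
Reactants: 9 α-chloro silylmethyl ether; 5 enediol diester
Product: 11 diacetal-bridged ring-A diester cycloadduct, via carbonyl ylide 10 (not isolated)
Conditions: CsF (6 equiv, flame-dried), 4 Å MS, MeCN, rt; 9 (3 equiv) in MeCN added over 8 h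
Reagents that add atoms: none
Why: Proposed new method: fluoride attacks the silicon of the easily ionised α-chloro ether 9, and 1,3-elimination of Me3SiF and CsCl frees the non-stabilised carbonyl ylide 10, whose high-lying HOMO adds in one concerted, suprafacial event to the ester-lowered LUMO of the tetrasubstituted C=C of 5 and so forms C1–C2 and C4–C5 together. The closest known reaction type is the (3+2) cycloaddition of carbonyl ylides released in this way with acrylates, fumarates, maleates and acetylenedicarboxylates, and captodative alkoxyacrylates are known to be good dipolarophiles, but a fully substituted enediol diester has not been used. Ring A is closed by the intermolecular [π4s+π2s] cycloaddition itself, both ring bonds being made in the same step. C1 and C5 receive cis oxygens and cis esters from suprafacial addition to the ring-locked Z-enediol, and their absolute sense comes from the (5R,6R)-diacetal: the two alkene faces are homotopic, but on each face one flank carries a pseudo-axial OMe, so the small CH2 terminus should bond on that flank (C5) and the ArCH terminus on the open flank (C1). C2 is controlled by the E (W-shaped) ylide reacting with its oxygen above the dioxine ring, the mode that keeps the inner ylide hydrogens off the pseudo-axial OMe and the aryl group away from the C1 ester, so that the aryl group ends cis to the C1 oxygen. The step therefore needs flank and endo/exo selectivity but no regioselectivity, since 5 is C2-symmetric; every stereoisomeric adduct is a diastereomer that chromatography can remove, and slow addition of 9 keeps the ylide dilute against dimerisation and closure to the oxirane.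

Step 6
Reactants: 11 cycloadduct diester
Product: 12 half-ester (C6 carboxylic acid on C5, C8 methyl ester on C1)
Conditions: LiOH (1.1 equiv), THF–MeOH–H2O, 0 °C → rt; cold 1 M HCl to pH 3
Reagents that add atoms: lithium hydroxide, [Li+].[OH-] (acid oxygen)
Why: Selective saponification (BAc2) on conformational grounds: in the diacetal-locked chair the C5 ester is equatorial and open, whereas the C1 ester is axial, 1,3-diaxial to an acetal OMe and next to C2, and equatorial esters hydrolyse much faster than axial ones; no centre can epimerise because neither ester has an α-hydrogen.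

Step 7
Reactants: 12 half-ester
Product: 14 ring-B lactone (C6=O, C8H2), via hydroxy acid 13 (not isolated)
Conditions: LiEt3BH (3.5 equiv), THF, 0 °C → rt; then 1 M HCl, 0 °C → rt
Reagents that add atoms: none
Why: Half-ester to lactone conversion: LiEt3BH only deprotonates the acid (carboxylates are inert to it) but reduces even hindered esters, and on acidification the cis-disposed C8 carbinol and C6 acid lactonise (5-exo-trig), which fixes C6 at the acyl level and C8 at the CH2 level.

Step 8
Reactants: 14 ring-B lactone; 15 1-benzyloxy-4-bromo-2-methoxybenzene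
Product: 17 hydroxy ketone (C6 aryl ketone, C8 carbinol; in equilibrium with its cyclic hemiketal), via aryllithium 16 (not isolated)
Conditions: 15 (1.3 equiv), n-BuLi (1.25 equiv), THF, −78 °C; then 14, −78 °C; H2O
Reagents that add atoms: none
Why: Bromine–lithium exchange and single 1,2-addition of an aryllithium to a γ-lactone, as in C-aryl glycoside synthesis; the hindered lithium hemiketal alkoxide does not collapse at −78 °C, so a second addition is not expected.

Step 9
Reactants: 17 hydroxy ketone
Product: 18 diol (C6 benzylic carbinol as epimer mixture, C8 primary carbinol)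
Conditions: LiAlH4 (1.5 equiv), THF, 0 °C
Reagents that add atoms: none
Why: Hydride reduction of the aryl ketone through its open form; the configuration of the new carbinol is left open because C6 is ionised in step 10.

Step 10
Reactants: 18 diol
Product: 19 1,5-O-[(2R,3R)-2,3-dimethoxybutane-2,3-diyl]-di-O-benzylprinsepiol
Conditions: CSA (10 mol %), 4 Å MS, CH2Cl2, 0 °C
Reagents that add atoms: none
Why: Acid-catalysed cyclodehydration through the p-benzyloxybenzylic cation (SN1, 5-exo capture by the C8 hydroxyl), the standard closure of furofuran lignans: C6 is set in the ring closure, the aryl group turning away from the axial C4 methylene into the open sector next to the C5 oxygen, which is the C2-symmetric arrangement, while the diacetal keeps the C5 oxygen from starting a semipinacol shift.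

Step 11
Reactants: 19 diacetal-protected di-O-benzylprinsepiol
Product: 20 di-O-benzylprinsepiol
Conditions: TFA–H2O (9:1), CH2Cl2, 0 °C, short contact; cold aq. NaHCO3
Reagents that add atoms: none
Why: Acid hydrolysis of the diacetal, speeded by the strain of a dioxane fused to two five-membered rings and carrying two 1,3-diaxial CH2/OMe contacts; the benzylic C2–O3 and C6–O7 bonds should hold during the short contact because each potential cation is flanked by an oxygenated quaternary carbon.

Step 12
Reactants: 20 di-O-benzylprinsepiol
Product: 21 prinsepiol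
Conditions: H2 (1 atm), 10% Pd/C, EtOAc–MeOH, rt, stopped at full debenzylation
Reagents that add atoms: none
Why: Hydrogenolysis of the two aryl benzyl ethers, which is much faster than that of the hindered dialkyl benzylic C–O bonds of the furofuran when the reaction is stopped after uptake of two equivalents; no stereocentre is touched.

## Compound list

1 | dimethyl L-tartrate, (2R,3R) | COC(=O)[C@H](O)[C@@H](O)C(=O)OC | starting material
2 | butane-2,3-dione | CC(=O)C(C)=O | starting material
3 | dimethyl (2R,3R,5R,6R)-5,6-dimethoxy-5,6-dimethyl-1,4-dioxane-2,3-dicarboxylate (esters equatorial, OMe axial) | COC(=O)[C@@H]1O[C@@](C)(OC)[C@](C)(OC)O[C@H]1C(=O)OC | intermediate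
4 | dimethyl (2R,3S,5R,6R)-2-iodo-5,6-dimethoxy-5,6-dimethyl-1,4-dioxane-2,3-dicarboxylate (iodine anti to the syn-axial OMe) | COC(=O)[C@@]1(I)O[C@@](C)(OC)[C@](C)(OC)O[C@H]1C(=O)OC | intermediate
5 | dimethyl (5R,6R)-5,6-dimethoxy-5,6-dimethyl-5,6-dihydro-1,4-dioxine-2,3-dicarboxylate | COC(=O)C1=C(C(=O)OC)O[C@@](C)(OC)[C@](C)(OC)O1 | intermediate
6 | 4-benzyloxy-3-methoxybenzaldehyde (O-benzylvanillin) | COc1cc(C=O)ccc1OCc1ccccc1 | starting material
7 | (trimethylsilyl)methanol | C[Si](C)(C)CO | starting material
8 | 4-benzyloxy-3-methoxybenzaldehyde bis[(trimethylsilyl)methyl] acetal | COc1cc(C(OC[Si](C)(C)C)OC[Si](C)(C)C)ccc1OCc1ccccc1 | intermediate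
9 | [chloro(4-benzyloxy-3-methoxyphenyl)methoxy]methyl-trimethylsilane, racemic | COc1cc(C(Cl)OC[Si](C)(C)C)ccc1OCc1ccccc1 | intermediate
10 | (E)-carbonyl ylide ArCH=O(+)–CH2(−) | COc1cc(/C=[O+]/[CH2-])ccc1OCc1ccccc1 | intermediate
11 | dimethyl 5-Ar-2,3-dimethoxy-2,3-dimethyl-tetrahydrofuro[3,4-b][1,4]dioxine-4a,7a-dicarboxylate; cis ring fusion, Ar on C2 cis to the C1 oxygen, acetal centres R,R, C1/C2/C5 arranged in space as in 21 | COc1cc([C@H]2OC[C@@]3(C(=O)OC)O[C@@](C)(OC)[C@](C)(OC)O[C@@]23C(=O)OC)ccc1OCc1ccccc1 | intermediate
12 | half-ester of 11: free acid on C5 (C6), methyl ester on C1 (C8) | COc1cc([C@H]2OC[C@@]3(C(=O)O)O[C@@](C)(OC)[C@](C)(OC)O[C@@]23C(=O)OC)ccc1OCc1ccccc1 | intermediate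
13 | hydroxy acid: acid on C5 (C6), CH2OH on C1 (C8) | COc1cc([C@H]2OC[C@@]3(C(=O)O)O[C@@](C)(OC)[C@](C)(OC)O[C@@]23CO)ccc1OCc1ccccc1 | intermediate
14 | ring-B γ-lactone C5–C6(=O)–O7–C8H2–C1, diacetal retained | COc1cc([C@H]2OC[C@@]3(C(=O)OC4)O[C@@](C)(OC)[C@](C)(OC)O[C@@]234)ccc1OCc1ccccc1 | intermediate
15 | 1-benzyloxy-4-bromo-2-methoxybenzene | COc1cc(Br)ccc1OCc1ccccc1 | starting material
16 | 4-benzyloxy-3-methoxyphenyllithium | [Li]c1ccc(OCc2ccccc2)c(OC)c1 | intermediate
17 | hydroxy ketone: Ar–C6(=O) on C5, CH2OH (C8) on C1, drawn in the open form | COc1cc([C@H]2OC[C@@]3(C(=O)c4ccc(OCc5ccccc5)c(OC)c4)O[C@@](C)(OC)[C@](C)(OC)O[C@@]23CO)ccc1OCc1ccccc1 | intermediate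
18 | diol: Ar–C6H(OH) on C5 (both epimers), CH2OH (C8) on C1 | COc1cc([C@H]2OC[C@@]3(C(O)c4ccc(OCc5ccccc5)c(OC)c4)O[C@@](C)(OC)[C@](C)(OC)O[C@@]23CO)ccc1OCc1ccccc1 | intermediate
19 | 1,5-O-[(2R,3R)-2,3-dimethoxybutane-2,3-diyl]-di-O-benzylprinsepiol, C2-symmetric, both aryl groups cis to the adjacent bridgehead oxygen | COc1cc([C@H]2OC[C@@]3([C@@H](c4ccc(OCc5ccccc5)c(OC)c4)OC6)O[C@@](C)(OC)[C@](C)(OC)O[C@@]236)ccc1OCc1ccccc1 | intermediate
20 | (1S,2R,5S,6R)-2,6-bis(4-benzyloxy-3-methoxyphenyl)-3,7-dioxabicyclo[3.3.0]octane-1,5-diol | COc1cc([C@H]2OC[C@]3(O)[C@@H](c4ccc(OCc5ccccc5)c(OC)c4)OC[C@]23O)ccc1OCc1ccccc1 | intermediate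
21 | prinsepiol, (1S,2R,5S,6R)-2,6-bis(4-hydroxy-3-methoxyphenyl)-3,7-dioxabicyclo[3.3.0]octane-1,5-diol | COc1cc([C@H]2OC[C@]3(O)[C@@H](c4ccc(O)c(OC)c4)OC[C@]23O)ccc1O | target

## Step count and risks

Total steps: 12. Longest linear sequence: 10 (steps 1, 2, 5–12; the branch 3, 4, 5–12 is equally long).

### Steps most likely to fail

**1. Step 5.**
- What may go wrong: the ylide may be used up by dimerisation, by electrocyclic closure to the oxirane or by capture with traces of aldehyde before it reaches the crowded tetrasubstituted alkene. The flank or endo/exo selectivity may also be poor.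
- Fallback (known chemistry only): it sets out from 3 and 6 and comes back at 19, passing 18.
- Diacetal 3 is deprotonated (LDA, THF, −78 °C) and added to 6. The aldehyde enters anti to the syn-axial OMe, so the new carbinol carbon (C2) ends equatorial and the ester axial, which gives the mono-aldol adduct F1.
- A second deprotonation (LDA, 2.2 equiv, −78 °C) and addition to 6 does the same at the other centre and gives the bis-aldol adduct F2.
- LiAlH4 (THF) reduces both esters (now C8 and C4) to the tetraol F3.
- CSA (cat., CH2Cl2, 0 °C) closes ring A to 18 and ring B to 19 through the benzylic cations, so the carbinol configurations of F1–F3 do not matter.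

**2. Step 6.**
- What may go wrong: discrimination between the two esters may be too weak, or hydrolysis may run on to the diacid.
- Fallback: it sets out from 11 and comes back at 14, and it moves the differentiation from the ester level to the alcohol level.
- LiAlH4 (THF, 0 °C → rt) gives the diol F4.
- TEMPO (20 mol %) and PhI(OAc)2 (2.5 equiv) in CH2Cl2 bring about oxidative lactonisation. The bulky oxoammonium salt takes the equatorial C6 carbinol first, and the lactol F5 is oxidised on to 14.

**3. Step 11.**
- What may go wrong: ionisation of the electron-rich benzylic C–O bonds may compete with acetal hydrolysis, leading to epimerisation at C2 and C6 or to loss of material.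
- Fallback: it sets out from 19 and comes back at 21, and it lowers the donor strength of the arenes before the acid step.
- H2 and Pd/C (EtOAc) give the diacetal-protected prinsepiol F6.
- Ac2O and pyridine give its bis(aryl acetate) F7. The bridgehead oxygens are still masked at this point.
- TFA–H2O then cleaves the diacetal of the now poorly ionisable system to prinsepiol di(aryl acetate) F8.
- K2CO3 in MeOH frees 21.

## Further compounds

F1 | step 5 | mono-aldol adduct of 3 with 6 (new carbinol carbon equatorial, geminal ester axial; carbinol epimers) | COC(=O)[C@@]1(C(O)c2ccc(OCc3ccccc3)c(OC)c2)O[C@@](C)(OC)[C@](C)(OC)O[C@H]1C(=O)OC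
F2 | step 5 | bis-aldol adduct (both carbinol carbons equatorial, both esters axial; carbinol epimers) | COC(=O)[C@@]1(C(O)c2ccc(OCc3ccccc3)c(OC)c2)O[C@@](C)(OC)[C@](C)(OC)O[C@]1(C(O)c2ccc(OCc3ccccc3)c(OC)c2)C(=O)OC
F3 | step 5 | tetraol from F2 (two benzylic carbinols, two axial CH2OH groups) | OC[C@@]1(C(O)c2ccc(OCc3ccccc3)c(OC)c2)O[C@@](C)(OC)[C@](C)(OC)O[C@]1(C(O)c2ccc(OCc3ccccc3)c(OC)c2)CO
F4 | step 6 | diol from 11 (CH2OH on C1 and on C5) | COc1cc([C@H]2OC[C@@]3(CO)O[C@@](C)(OC)[C@](C)(OC)O[C@@]23CO)ccc1OCc1ccccc1
F5 | step 6 | ring-B lactol (C6 hemiacetal, anomer mixture) | COc1cc([C@H]2OC[C@@]3(C(O)OC4)O[C@@](C)(OC)[C@](C)(OC)O[C@@]234)ccc1OCc1ccccc1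
F6 | step 11 | diacetal-protected prinsepiol (free phenols) | COc1cc([C@H]2OC[C@@]3([C@@H](c4ccc(O)c(OC)c4)OC5)O[C@@](C)(OC)[C@](C)(OC)O[C@@]235)ccc1O
F7 | step 11 | diacetal-protected prinsepiol bis(aryl acetate) | COc1cc([C@H]2OC[C@@]3([C@@H](c4ccc(OC(C)=O)c(OC)c4)OC5)O[C@@](C)(OC)[C@](C)(OC)O[C@@]235)ccc1OC(C)=O
F8 | step 11 | prinsepiol bis(aryl acetate) | COc1cc([C@H]2OC[C@]3(O)[C@@H](c4ccc(OC(C)=O)c(OC)c4)OC[C@]23O)ccc1OC(C)=O
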